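The vessel is a closed, stirred flask of two liquid phases: reagent crosses from the second phase into the reaction phase and turns substrate into target, which crosses over, crystallises or decomposes.

substrate 0.020 M; reagent in the second phase 0.700 equiv; time 1.5 min; volume of the second phase over the first 0.25

    reagent in the reaction phase ⇌ reagent in the second phase, rate k1*([reagent in the reaction phase] - [reagent in the second phase]/K1) per volume of the first phase (K1 = 0.34, k1 = 0.119 s⁻¹)
    substrate + reagent in the reaction phase → target (k2 = 3.22 L mol⁻¹ s⁻¹)
    target ⇌ product in the second phase, rate k3*([target] - [product in the second phase]/K3) per volume of the first phase (K3 = 1.2, k3 = 0.0738 s⁻¹)
    target → decomposed product (k4 = 0.0180 s⁻¹)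
    crystals ⇌ target, rate k5*(cs5 - [target]) while solid is left; crystals form when [target] > cs5 (cs5 = 1.4 mM, k5 = 2.01 s⁻¹)

- target is meant together with its product in the second phase and crystals
- in the second phase: reagent in the second phase, product in the second phase; everything else is in the first
- charges count per volume of the first phase; a concentration in a rate is the amount of a species over the volume of its own phase; every rate counts per litre of the first phase
- solid, in amounts per volume of the solution: crystals
- run time (flask): 1.5 min

* amount of target and product in the second phase and crystals together at 1.5 min, in percent of the substrate charged
* the change that raises the amount of target and product in the second phase and crystals together at 1.5 min, in percent of the substrate charged most ("none" if none brings more than 2 percentage points) (Saturday's / Tuesday's / Wednesday's / Friday's / none)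
* amount of target and product in the second phase and crystals together at 1.5 min, in percent of the substrate charged, after Saturday's

- Saturday's: doubling the solubility in step 5, all else as stated
- Tuesday's: doubling the amount of reagent in the second phase, all else as stated
- Wednesday's: doubling the dissolution coefficient of step 5, all else as stated
- Friday's: doubling the transfer coefficient of step 3, all else as stated

Turned into times, the constants draw the curve of target with its other forms. Reagent crosses in 0.658 s, far less than the 1.5 min of the run, so the lag is short and 92.2% of the reagent stands in the reaction phase. The starting slope is then 0.831 mM s⁻¹, and c(target) reaches the solubility 1.4 mM after about 2.34 s. That is the first knee. Crystals respond within 0.498 s, far less than the 1.5 min of the run, so while they stand c(target) stays near solubility, and decomposition turns from first-order to zero-order. Its constant rate is the leak, the decomposition constant times the solubility, 1.51 mM min⁻¹.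

The reagent is the limiting reagent, so the ceiling is 70.0%. My second-order integration leaves 0.985 mM of reagent at 1.5 min, so 65.1% has formed. Formation falls to the leak at about 1.35 min, which is the summit. The curve then slides down at the leak while crystals last. After them it decays towards zero with a half-life of 0.834 min, longer than the 0.64 min of dissolved target by step 4 alone, because the curve also counts product in the second phase, which does not decompose there.

Over 1.5 min the leak costs 11.3%, so I reckon 53.8%. Saturday's doubles the leak, giving 42.5%. Tuesday's makes substrate limiting, forms 96.3% and leaves 85.0%. Wednesday's shortens a time already brief, and so does Friday's, whose crossing takes 3.13 s, far less than the 1.5 min of the run.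

The forecast gives 53.5%, Tuesday's and 42.7%, on the grounds that “Crystals then clamp it”.

The simulation gives 53.4%, names Tuesday's with a gain of 31 percentage points, and gives 42.8% after Saturday's. At 1.50 min the flask holds crystals at 44.4% of the substrate charged and decomposed product at 11.5%, against 11.3% from the leak. The neighbour flask with 0.034 M of substrate, a larger charge, holds crystals at 56.1% at that time. The same leak spread over its charge comes to 6.66%, and that flask holds decomposed product at 7.12%.

The rate constants are made up; the run is a simulation.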